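**Retrosynthetic overview**

1. Feature: ring A (C4a, C5, C6, C7, C8, C8a) is a resorcinol with oxygen on C7 and C8a, prenyl on C8 between them, the C4 acyl carbon on C4a and hydrogen on C5 and C6. This is the imprint of a folded C4–C4a–C8a–C8–C7–C6–C5 poly-β-carbonyl chain in which C8 is a doubly activated methine and C5 sits at the aldehyde level.
2. Ring C (last): O1–C2 and C2–C3 are cut back to deoxybenzoin 17 plus a one-carbon unit. 17 is cut at C4–CH2 into benzodioxinone 13 and benzyl Grignard reagent 16; ring B is bought intact.
3. Ring A (key): the C4a–C5 bond of benzodioxinone 12 is cut back to the open-chain keto-dioxinone 9. The dioxinone masks C4=O and the C8a oxygen; a β-methoxy enone masks C5 and the C7 ketone.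
4. 9 is cut at C8–prenyl (palladium-catalysed allylation with carbonate 8) and at C7–C8 (acylation of the dienolate of dioxinone 4 with acid chloride 3).
5. Ring order: ring B purchased, ring A in step 6, ring C in step 11.

Key step: step 6

Assumption: the target is achiral, so the single stereocentre of 9 (the future C8) is carried as the racemate and is erased on aromatisation; the E-alkene of the acyl unit comes unchanged from methyl (E)-3-methoxyacrylate.

**Route**

Step 1
Reactants: 1 methyl (E)-3-methoxyacrylate
Product: 2 sodium (E)-3-methoxyacrylate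
Conditions: NaOH (1.0 equiv), H2O/MeOH, 50 °C; evaporate, dry in vacuo
Reagents that add atoms: sodium hydroxide, [Na+].[OH-]
Why: Saponification of the ester by acyl–oxygen cleavage should give the dry carboxylate salt without touching the E-enol ether, which is stable to base.

Step 2
Reactants: 2 sodium (E)-3-methoxyacrylate
Product: 3 (E)-3-methoxyacryloyl chloride
Conditions: (COCl)2, DMF (cat.), Et2O, 0 °C to rt; filter, distil
Reagents that add atoms: oxalyl chloride, O=C(Cl)C(=O)Cl
Why: Acid chloride formation from the carboxylate salt under Vilsmeier-type catalysis stays non-acidic, so the acid-labile enol ether should survive.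

Step 3
Reactants: 4 2,2,6-trimethyl-4H-1,3-dioxin-4-one; 3 (E)-3-methoxyacryloyl chloride
Product: 6 (E)-6-(4-methoxy-2-oxobut-3-enyl)-2,2-dimethyl-4H-1,3-dioxin-4-one, via lithium 2,2-dimethyl-6-methylidene-1,3-dioxin-4-olate 5 (not isolated)
Conditions: 4 (2.0 equiv), LiN(SiMe3)2 (2.0 equiv), THF, −78 °C; then 3 (1.0 equiv), −78 °C; AcOH quench at −78 °C
Reagents that add atoms: none
Why: Claisen-type γ-C-acylation of the extended lithium dienolate by the acid chloride (1,2-attack at the acyl carbon outruns attack at the β-alkoxy carbon) should form the C7–C8 bond, the second equivalent of dienolate absorbing the acidic proton of the product.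

Step 4
Reactants: 7 3-methylbut-2-en-1-ol
Product: 8 methyl 3-methylbut-2-enyl carbonate
Conditions: ClCO2Me, pyridine, CH2Cl2, 0 °C
Reagents that add atoms: methyl chloroformate, COC(=O)Cl
Why: O-acylation of the primary allylic alcohol with a chloroformate is a routine carbonate synthesis.

Step 5
Reactants: 6 (E)-6-(4-methoxy-2-oxobut-3-enyl)-2,2-dimethyl-4H-1,3-dioxin-4-one; 8 methyl 3-methylbut-2-enyl carbonate
Product: 9 racemic (E)-4-(2,2-dimethyl-4-oxo-4H-1,3-dioxin-6-yl)-1-methoxy-7-methylocta-1,6-dien-3-one
Conditions: Pd(PPh3)4 (5 mol %), 8 (1.0 equiv), THF, 0 °C to rt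
Reagents that add atoms: none
Why: Tsuji–Trost allylic alkylation: zerovalent palladium ionises the carbonate to a π-prenyl complex and methoxide, which deprotonates the only doubly activated methylene, and the soft enolate should attack the unsubstituted allyl terminus to give the linear prenyl group on the future C8; the new stereocentre is formed racemic without control.

Step 6
Reactants: 9 racemic (E)-4-(2,2-dimethyl-4-oxo-4H-1,3-dioxin-6-yl)-1-methoxy-7-methylocta-1,6-dien-3-one
Product: 12 7-hydroxy-2,2-dimethyl-8-(3-methylbut-2-enyl)-4H-benzo[d][1,3]dioxin-4-one, via 5-methoxy-5,6-dihydro conjugate adduct 10 (not isolated), via 4aH-dienone tautomer 11 (not isolated)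
Conditions: Et3N (3 equiv), CH2Cl2 (0.02 M), rt to 40 °C; aq. NH4Cl
Reagents that add atoms: none
Why: Proposed new method: Et3N removes the C8 methine proton (flanked by the C7 ketone and the dioxinone vinylogous ester) to give a cross-conjugated dienolate whose C4a (dioxinone C5) adds to C5, the β-carbon of the methoxy enone, forming adduct 10; E1cB loss of methoxide gives dienone 11 and prototropy from C4a to O7 gives phenol 12. The closest known reaction is the amine- or carbonate-mediated aldol cycloaromatisation of diketo-dioxinones to resorcylate acetonides, together with formal [3+3] benzannulations of 1,3-dicarbonyl dianion equivalents with β-alkoxy enones; what is new is that a vinylogous ester at the aldehyde oxidation level replaces the terminal ketone, so addition–elimination takes the place of aldol–dehydration. Ring A closes in a 6-endo-trig mode, which can equally be read as a 6π-electrocyclisation of the C4a=C8a–C8=C7(O−)–C6=C5 oxido-triene followed by elimination. No stereocentre is created: the racemic C8 methine and the transient C4a and C5 centres all become sp2. The step needs C-attack from C4a rather than from C8 or oxygen, which the substrate secures because C8 could only close a four-membered ring, O-adducts are reversible, and only the C4a adduct can lose methanol and aromatise, an irreversible sink. Working at or below 40 °C keeps the dioxinone from retro-[4+2] opening to the acyl ketene, and the prenyl position is already fixed on C8 before the ring exists.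

Step 7
Reactants: 12 7-hydroxy-2,2-dimethyl-8-(3-methylbut-2-enyl)-4H-benzo[d][1,3]dioxin-4-one
Product: 13 7-methoxy-2,2-dimethyl-8-(3-methylbut-2-enyl)-4H-benzo[d][1,3]dioxin-4-one
Conditions: MeI, K2CO3, acetone, 50 °C
Reagents that add atoms: iodomethane, CI
Why: Williamson etherification of the only free phenol; the benzodioxinone and the prenyl alkene are inert to K2CO3 and MeI.

Step 8
Reactants: 14 2,4,5-trimethoxybenzyl alcohol
Product: 15 1-(chloromethyl)-2,4,5-trimethoxybenzene
Conditions: SOCl2, CH2Cl2, 0 °C; concentrate cold, use at once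
Reagents that add atoms: thionyl chloride, O=S(Cl)Cl
Why: Chlorodehydroxylation of an electron-rich benzylic alcohol via its chlorosulfite is fast at 0 °C; the labile chloride is not stored.

Step 9
Reactants: 15 1-(chloromethyl)-2,4,5-trimethoxybenzene
Product: 16 (2,4,5-trimethoxybenzyl)magnesium chloride (titrated solution)
Conditions: Mg turnings (activated, excess), 2-MeTHF, 0 °C, slow addition
Reagents that add atoms: magnesium, [Mg]
Why: Grignard formation by oxidative insertion of magnesium into the benzylic C–Cl bond; the chloride, high dilution, excess metal and 2-MeTHF are chosen to hold back Wurtz homocoupling.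

Step 10
Reactants: 13 7-methoxy-2,2-dimethyl-8-(3-methylbut-2-enyl)-4H-benzo[d][1,3]dioxin-4-one; 16 (2,4,5-trimethoxybenzyl)magnesium chloride
Product: 17 1-[2-hydroxy-4-methoxy-3-(3-methylbut-2-enyl)phenyl]-2-(2,4,5-trimethoxyphenyl)ethanone
Conditions: 16 (2.5 equiv), THF, −78 to 0 °C; aq. NH4Cl
Reagents that add atoms: none
Why: Nucleophilic acyl substitution by the Grignard reagent at C4: the tetrahedral intermediate collapses with loss of acetone to the magnesium phenoxide of the ketone, which phenoxide donation and enolisation of the benzylic ketone should protect from a second addition (the excess covers reagent lost to the released acetone).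

Step 11
Reactants: 17 1-[2-hydroxy-4-methoxy-3-(3-methylbut-2-enyl)phenyl]-2-(2,4,5-trimethoxyphenyl)ethanone
Product: 19 prebarbigerone [7-methoxy-8-(3-methylbut-2-enyl)-3-(2,4,5-trimethoxyphenyl)-4H-chromen-4-one], via 3-(dimethylamino)propenone enaminone 18 (not isolated)
Conditions: Me2NCH(OMe)2 (3 equiv), toluene, 90 °C
Reagents that add atoms: N,N-dimethylformamide dimethyl acetal, COC(OC)N(C)C
Why: One-carbon isoflavone annulation: the active methylene condenses with the amide acetal to the enaminone, and the ortho phenol closes ring C by 6-endo addition–elimination with loss of dimethylamine under neutral conditions that spare the prenyl group.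

**Compound list**

1 | methyl (E)-3-methoxyacrylate | CO/C=C/C(=O)OC | starting material
2 | sodium (E)-3-methoxyacrylate | CO/C=C/C(=O)[O-].[Na+] | intermediate
3 | (E)-3-methoxyacryloyl chloride | CO/C=C/C(=O)Cl | intermediate
4 | 2,2,6-trimethyl-4H-1,3-dioxin-4-one | CC1=CC(=O)OC(C)(C)O1 | starting material
5 | lithium 2,2-dimethyl-6-methylidene-1,3-dioxin-4-olate (lithium dienolate of 4) | C=C1C=C([O-])OC(C)(C)O1.[Li+] | intermediate
6 | (E)-6-(4-methoxy-2-oxobut-3-enyl)-2,2-dimethyl-4H-1,3-dioxin-4-one | CC1(C)OC(=O)C=C(O1)CC(=O)/C=C/OC | intermediate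
7 | 3-methylbut-2-en-1-ol | CC(C)=CCO | starting material
8 | methyl 3-methylbut-2-enyl carbonate | COC(=O)OCC=C(C)C | intermediate
9 | racemic (E)-4-(2,2-dimethyl-4-oxo-4H-1,3-dioxin-6-yl)-1-methoxy-7-methylocta-1,6-dien-3-one | CC1(C)OC(=O)C=C(O1)C(CC=C(C)C)C(=O)/C=C/OC | intermediate
10 | 5-methoxy-2,2-dimethyl-8-(3-methylbut-2-enyl)-4a,5-dihydro-4H-benzo[d][1,3]dioxine-4,7(6H)-dione (conjugate adduct, neutral keto form, mixture of diastereomers) | CC1(C)OC(=O)C2C(OC)CC(=O)C(CC=C(C)C)=C2O1 | intermediate
11 | 2,2-dimethyl-8-(3-methylbut-2-enyl)-4aH-benzo[d][1,3]dioxine-4,7-dione (dienone tautomer of 12, racemic) | CC1(C)OC(=O)C2C=CC(=O)C(CC=C(C)C)=C2O1 | intermediate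
12 | 7-hydroxy-2,2-dimethyl-8-(3-methylbut-2-enyl)-4H-benzo[d][1,3]dioxin-4-one | CC1(C)OC(=O)c2ccc(O)c(CC=C(C)C)c2O1 | intermediate
13 | 7-methoxy-2,2-dimethyl-8-(3-methylbut-2-enyl)-4H-benzo[d][1,3]dioxin-4-one | CC1(C)OC(=O)c2ccc(OC)c(CC=C(C)C)c2O1 | intermediate
14 | 2,4,5-trimethoxybenzyl alcohol | COc1cc(OC)c(CO)cc1OC | starting material
15 | 1-(chloromethyl)-2,4,5-trimethoxybenzene | COc1cc(OC)c(CCl)cc1OC | intermediate
16 | (2,4,5-trimethoxybenzyl)magnesium chloride | COc1cc(OC)c(C[Mg]Cl)cc1OC | intermediate
17 | 1-[2-hydroxy-4-methoxy-3-(3-methylbut-2-enyl)phenyl]-2-(2,4,5-trimethoxyphenyl)ethanone | COc1cc(OC)c(CC(=O)c2ccc(OC)c(CC=C(C)C)c2O)cc1OC | intermediate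
18 | 3-(dimethylamino)-1-[2-hydroxy-4-methoxy-3-(3-methylbut-2-enyl)phenyl]-2-(2,4,5-trimethoxyphenyl)prop-2-en-1-one (alkene geometry not defined) | COc1cc(OC)c(C(=CN(C)C)C(=O)c2ccc(OC)c(CC=C(C)C)c2O)cc1OC | intermediate
19 | prebarbigerone, 7-methoxy-8-(3-methylbut-2-enyl)-3-(2,4,5-trimethoxyphenyl)-4H-chromen-4-one | COc1cc(OC)c(-c2coc3c(CC=C(C)C)c(OC)ccc3c2=O)cc1OC | target

**Step count**

Total: 11 steps. Longest linear sequence: 8 steps (1, 2, 3, 5, 6, 7, 10, 11).

**Steps most likely to fail**

Step 6 (proposed new method). The dienolate may fail to close onto the weakly electrophilic vinylogous ester. Intermolecular conjugate addition through the unhindered enol ether terminus could then lead to oligomers. If the mixture is warmed to force the reaction, retro-[4+2] opening of the dioxinone to the acyl ketene and lactonisation to a pyranone could take over. Within the step, Cs2CO3 in THF or catalytic DBU would be tried first. The fallback takes ring A from the aromatic pool and attaches only the prenyl group; it sets out from carbonate 8 and comes back at 12. Commercial 2,4-dihydroxybenzoic acid would be condensed with acetone in trifluoroacetic anhydride and trifluoroacetic acid to give 7-hydroxy-2,2-dimethyl-4H-benzo[d][1,3]dioxin-4-one F1. F1 and 8 with Pd(PPh3)4 in THF at 0 °C for a short time should give the kinetically preferred tertiary ether 2,2-dimethyl-7-(2-methylbut-3-en-2-yloxy)-4H-benzo[d][1,3]dioxin-4-one F2, by phenoxide attack at the substituted terminus of the π-prenyl complex. An aromatic Claisen rearrangement of F2 in N,N-diethylaniline at about 140 °C should then deliver the prenyl group mainly to C8, the ortho carbon between the two oxygens, to give 12; the C6 isomer would be removed by chromatography.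

Step 10. Wurtz homocoupling during formation of the electron-rich benzyl Grignard reagent, consumption of the reagent by the released acetone, a second addition to the new ketone, or ortho attack of the ambident benzyl nucleophile could erode the yield. The fallback replaces the Grignard reagent by a stabilised sulfonyl carbanion; it sets out from chloride 15 and benzodioxinone 13 and comes back at 17. Chloride 15 and PhSO2Na in DMF would give 1,2,4-trimethoxy-5-[(phenylsulfonyl)methyl]benzene F3. Deprotonation with n-butyllithium in THF at −78 °C would give lithium (phenylsulfonyl)(2,4,5-trimethoxyphenyl)methanide F4, two equivalents of which would open 13 with loss of acetone to the β-keto sulfone 1-[2-hydroxy-4-methoxy-3-(3-methylbut-2-enyl)phenyl]-2-(phenylsulfonyl)-2-(2,4,5-trimethoxyphenyl)ethanone F5. The enolate of F5 cannot add a second nucleophile. Reductive desulfonylation with zinc dust in acetic acid/THF should then give 17.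

Step 5. Over-prenylation of the still acidic product, attack at the substituted allyl terminus (1,1-dimethylallyl isomer), or premature ring closure of unprenylated 6 under the methoxide released could spoil the allylation. The fallback reverses the order of the two C–C bond formations so that no palladium and no unprenylated keto-dioxinone are involved; it sets out from dienolate 5 (from dioxinone 4) and comes back at 9. Dienolate 5 would be alkylated at its γ-carbon with prenyl bromide in THF/DMPU at −78 °C to give 2,2-dimethyl-6-(4-methylpent-3-enyl)-4H-1,3-dioxin-4-one F6. Deprotonation of F6 with LiN(SiMe3)2 would give lithium 2,2-dimethyl-6-(4-methylpent-3-enylidene)-1,3-dioxin-4-olate F7, and γ-acylation of F7 with acid chloride 3 at −78 °C should give 9 directly, with the prenyl group already on the future C8.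

**Further compounds**

F1 | step 6 | 7-hydroxy-2,2-dimethyl-4H-benzo[d][1,3]dioxin-4-one | CC1(C)OC(=O)c2ccc(O)cc2O1
F2 | step 6 | 2,2-dimethyl-7-(2-methylbut-3-en-2-yloxy)-4H-benzo[d][1,3]dioxin-4-one | CC1(C)OC(=O)c2ccc(OC(C)(C)C=C)cc2O1
F3 | step 10 | 1,2,4-trimethoxy-5-[(phenylsulfonyl)methyl]benzene | COc1cc(OC)c(CS(=O)(=O)c2ccccc2)cc1OC
F4 | step 10 | lithium (phenylsulfonyl)(2,4,5-trimethoxyphenyl)methanide | COc1cc(OC)c([CH-]S(=O)(=O)c2ccccc2)cc1OC.[Li+]
F5 | step 10 | 1-[2-hydroxy-4-methoxy-3-(3-methylbut-2-enyl)phenyl]-2-(phenylsulfonyl)-2-(2,4,5-trimethoxyphenyl)ethanone | COc1cc(OC)c(C(C(=O)c2ccc(OC)c(CC=C(C)C)c2O)S(=O)(=O)c2ccccc2)cc1OC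
F6 | step 5 | 2,2-dimethyl-6-(4-methylpent-3-enyl)-4H-1,3-dioxin-4-one | CC(C)=CCCC1=CC(=O)OC(C)(C)O1
F7 | step 5 | lithium 2,2-dimethyl-6-(4-methylpent-3-enylidene)-1,3-dioxin-4-olate | CC(C)=CCC=C1C=C([O-])OC(C)(C)O1.[Li+]
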